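**Retrosynthetic overview**
1. Ring C is disconnected last. O1–C2 and the C2=C3 unsaturation come from oxidative cyclisation of a 2'-hydroxychalcone. Its Cα=Cβ bond comes from a Claisen–Schmidt condensation of a ring A methyl ketone with 3,4,5-trimethoxybenzaldehyde (ring B is bought).
2. The strategy rests on ring A. It has four neighbouring substituted carbons (C8a–O, C4a–acyl, C5–OMe, C6–O) beside two unsubstituted CH positions (C7, C8), and the oxygens at C8a and C6 are para to each other, so ring A is a hydroquinone.
3. That hydroquinone is unravelled to a 4-hydroxy-4-vinylcyclobutenone: ketone carbon = C8a, C2 = C4a, C3 (OMe) = C5, carbinol carbon = C6, vinyl = C7 and C8. The bond formed is C8–C8a.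
4. The cyclobutenone is assembled from dimethyl squarate by two carbonyl additions: first 1-ethoxyvinyllithium (a masked acetyl group) with 1,3-carbonyl transposition, then vinylmagnesium bromide.
5. Ring order: four-membered ring (bought), ring A (step 3), ring C (step 7).

Key step: step 3

Remark: the target has no stereocentre. All chiral intermediates are racemic and their stereocentres vanish later. Flavone numbering (O1 to C8a) is used for the target, and C1 (C=O) to C4 (carbinol) for the cyclobutenone.

Step 1
Reactants: 1 ethyl vinyl ether; 2 dimethyl squarate (3,4-dimethoxycyclobut-3-ene-1,2-dione)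
Product: 6 3-(1-ethoxyvinyl)-4-methoxycyclobut-3-ene-1,2-dione, via 1-ethoxyvinyllithium 3 (not isolated), via lithium alkoxide adduct 4 (not isolated), via tertiary trifluoroacetate 5 (not isolated)
Conditions: 1 (1.6 equiv), t-BuLi (1.1 equiv), THF, −78 → 0 °C; 2 (1.0 equiv), THF, −78 °C; (CF3CO)2O (1.2 equiv), −78 °C; sat. aq NaHCO3, −78 °C → rt; Et3N-deactivated silica
Reagents that add atoms: water, O (new carbonyl oxygen of 6); tert-butyllithium, [Li]C(C)(C)C (lithium of 3 and 4 only); trifluoroacetic anhydride, O=C(OC(=O)C(F)(F)F)C(F)(F)F (acyl group of 5 only)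
Why: α-Lithiation of the enol ether gives an acetyl anion equivalent that adds 1,2 to one squarate carbonyl, and O-trifluoroacetylation of the lithium alkoxide, ionisation, attack of water at the methoxy-stabilised cation terminus and loss of methanol then effect the known 1,3-carbonyl transposition of squarate adducts to 3-substituted 4-alkoxycyclobutenediones, while acylating the alkoxide instead of the free alcohol keeps strong acid out of the flask until the cold bicarbonate quench and so spares the enol ether.

Step 2
Reactants: 6 3-(1-ethoxyvinyl)-4-methoxycyclobut-3-ene-1,2-dione; 7 vinylmagnesium bromide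
Product: 8 racemic 2-(1-ethoxyvinyl)-4-hydroxy-3-methoxy-4-vinylcyclobut-2-en-1-one
Conditions: 7 (1.05 equiv, 1.0 M in THF), THF, −78 °C; sat. aq NH4Cl, −78 °C → 0 °C; Et3N-deactivated silica
Reagents that add atoms: none
Why: This is a 1,2-addition of a Grignard reagent to a cyclobutenedione, in which the carbonyl next to the methoxy-bearing carbon is a plain enone carbonyl and the other is deactivated as a vinylogous ester, so attack should occur at the former and give racemic 8 (its single stereocentre is uncontrolled and is erased in step 3), and attack at the other carbonyl would do no harm because ring expansion then leads to the same hydroquinone, C7 and C8 both being CH and both ring oxygens ending as free OH.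

Step 3
Reactants: 8 racemic 2-(1-ethoxyvinyl)-4-hydroxy-3-methoxy-4-vinylcyclobut-2-en-1-one
Product: 11 2-(1-ethoxyvinyl)-3-methoxybenzene-1,4-diol, via dienylketene 9 (not isolated), via cyclohexadienone 10 (not isolated)
Conditions: toluene (0.02 M, degassed), 110 °C, Ar, base-washed glassware; crude 11 taken on directly
Reagents that add atoms: none
Why: Heating breaks the C1–C4 bond of 8 (ketone carbon to carbinol carbon) in a conrotatory four-electron electrocyclic opening in which the donor hydroxyl turns outward and thereby forces the vinyl group inward, so that dienylketene 9 forms with the vinyl terminus next to the ketene carbon. A disrotatory six-electron electrocyclisation then joins these two carbons (the future C8a–C8 bond) and closes the six-membered carbocycle as cyclohexadienone 10, whose enolisation to the aromatic hydroquinone 11 makes the sequence irreversible. The closest known reaction type is the Moore-type thermal ring expansion of 4-alkenyl-4-hydroxycyclobutenones to hydroquinones, applied here to a 2-(1-alkoxyvinyl) member of the class. No stereocentre is created, and the racemic carbinol centre of 8 disappears on aromatisation. Two selectivities are needed: inward rotation of the vinyl group, which the outward preference of the oxygen donor at C4 secures, and closure onto the vinyl arm instead of the 1-ethoxyvinyl arm at C2, which is secured because the latter path is only a reversible four-electron return to a strained cyclobutenone while the six-electron path is drained by aromatisation. The substitution pattern follows from the connectivity of the four-membered ring (C1 to C8a–OH, C2 to C4a, C3 to C5–OMe, C4 to C6–OH, vinyl to C7–H and C8–H), and dilute, degassed, acid-free conditions should keep the enol ether and the hydroquinone intact.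

Step 4
Reactants: 11 2-(1-ethoxyvinyl)-3-methoxybenzene-1,4-diol
Product: 12 1-(3,6-dihydroxy-2-methoxyphenyl)ethan-1-one
Conditions: 0.5 M aq HCl (cat.), THF (degassed), 0 °C → rt, Ar
Reagents that add atoms: water, O
Why: Acid-catalysed enol ether hydrolysis (C-protonation, hydration of the oxocarbenium ion, loss of ethanol) is fast for an α-aryl enol ether on an electron-rich ring, any ketal-type adducts that phenol addition may have formed in step 3 are funnelled to the same ketone, and the product is stabilised by the hydrogen bond between the ortho hydroxyl and the carbonyl group.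

Step 5
Reactants: 12 1-(3,6-dihydroxy-2-methoxyphenyl)ethan-1-one
Product: 13 1-(6-hydroxy-2,3-dimethoxyphenyl)ethan-1-one
Conditions: MeI (1.05 equiv), K2CO3 (1.1 equiv), acetone, Ar, rt → 45 °C
Reagents that add atoms: iodomethane, CI
Why: Williamson-type O-methylation under weak base distinguishes the two phenols because the hydroxyl ortho to the acetyl group is held in a strong intramolecular hydrogen bond, so one equivalent of MeI should go to the free hydroxyl (future C6–O), a selectivity that is standard for 2,5-dihydroxyacetophenones.

Step 6
Reactants: 13 1-(6-hydroxy-2,3-dimethoxyphenyl)ethan-1-one; 14 3,4,5-trimethoxybenzaldehyde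
Product: 15 (E)-1-(6-hydroxy-2,3-dimethoxyphenyl)-3-(3,4,5-trimethoxyphenyl)prop-2-en-1-one
Conditions: 14 (1.1 equiv), KOH (50% aq, 5 equiv), EtOH, rt; then 1 M HCl to pH 4
Reagents that add atoms: none
Why: In this Claisen–Schmidt condensation the methyl ketone enolate adds to the non-enolisable aldehyde and E1cB dehydration gives the conjugated enone with thermodynamically set (E)-geometry, and partial ring closure to flavanone 16 is of no consequence because step 7 converts both.

Step 7
Reactants: 15 (E)-1-(6-hydroxy-2,3-dimethoxyphenyl)-3-(3,4,5-trimethoxyphenyl)prop-2-en-1-one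
Product: 17 cerosilin B (5,6-dimethoxy-2-(3,4,5-trimethoxyphenyl)-4H-chromen-4-one), via flavanone 16 (not isolated)
Conditions: I2 (10 mol %), DMSO, 120 °C
Reagents that add atoms: none
Why: In this iodine-catalysed oxidative cyclisation of a 2'-hydroxychalcone, 6-endo oxa-Michael closure forms O1–C2 (ring C), iodination at C3 and loss of HI install C2=C3, and DMSO reoxidises HI to I2, which keeps the HI level low enough that the peri C5 methyl ether should survive if heating is stopped at full conversion.

**Compound list**
1 | ethyl vinyl ether | C=COCC | starting material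
2 | dimethyl squarate | COC1=C(OC)C(=O)C1=O | starting material
3 | 1-ethoxyvinyllithium | [Li]C(=C)OCC | intermediate
4 | lithium 1-(1-ethoxyvinyl)-2,3-dimethoxy-4-oxocyclobut-2-en-1-olate (racemic) | [Li+].[O-]C1(C(=C)OCC)C(OC)=C(OC)C1=O | intermediate
5 | 1-(1-ethoxyvinyl)-2,3-dimethoxy-4-oxocyclobut-2-en-1-yl trifluoroacetate (racemic) | C=C(OCC)C1(OC(=O)C(F)(F)F)C(OC)=C(OC)C1=O | intermediate
6 | 3-(1-ethoxyvinyl)-4-methoxycyclobut-3-ene-1,2-dione | C=C(OCC)C1=C(OC)C(=O)C1=O | intermediate
7 | vinylmagnesium bromide | C=C[Mg]Br | starting material
8 | 2-(1-ethoxyvinyl)-4-hydroxy-3-methoxy-4-vinylcyclobut-2-en-1-one (racemic) | C=CC1(O)C(OC)=C(C(=C)OCC)C1=O | intermediate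
9 | (3Z)-2-(1-ethoxyvinyl)-4-hydroxy-3-methoxyhexa-1,3,5-trien-1-one (dienylketene) | O=C=C(C(=C)OCC)/C(OC)=C(/O)C=C | intermediate
10 | 2-(1-ethoxyvinyl)-4-hydroxy-3-methoxycyclohexa-2,4-dien-1-one | O=C1CC=C(O)C(OC)=C1C(=C)OCC | intermediate
11 | 2-(1-ethoxyvinyl)-3-methoxybenzene-1,4-diol | C=C(OCC)c1c(O)ccc(O)c1OC | intermediate
12 | 1-(3,6-dihydroxy-2-methoxyphenyl)ethan-1-one | CC(=O)c1c(O)ccc(O)c1OC | intermediate
13 | 1-(6-hydroxy-2,3-dimethoxyphenyl)ethan-1-one | CC(=O)c1c(O)ccc(OC)c1OC | intermediate
14 | 3,4,5-trimethoxybenzaldehyde | COc1cc(C=O)cc(OC)c1OC | starting material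
15 | (E)-1-(6-hydroxy-2,3-dimethoxyphenyl)-3-(3,4,5-trimethoxyphenyl)prop-2-en-1-one | COc1cc(/C=C/C(=O)c2c(O)ccc(OC)c2OC)cc(OC)c1OC | intermediate
16 | 5,6-dimethoxy-2-(3,4,5-trimethoxyphenyl)chroman-4-one (racemic flavanone) | COc1cc(C2CC(=O)c3c(OC)c(OC)ccc3O2)cc(OC)c1OC | intermediate
17 | cerosilin B, 5,6-dimethoxy-2-(3,4,5-trimethoxyphenyl)-4H-chromen-4-one | COc1cc(-c2cc(=O)c3c(OC)c(OC)ccc3o2)cc(OC)c1OC | target

**Total step count:** 7. **Longest linear sequence:** 7 steps (from 1 and 2 to 17).

**Steps most likely to fail**

1. Step 3. Traces of air may oxidise the emerging hydroquinone, and the new phenolic hydroxyls may transfer a proton to the enol ether at 110 °C. Both processes lead to oligomerisation.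
Fallback: this sets out from 8, which must first be freed of any regioisomer because the convergence noted in step 2 is lost here. The carbinol would be O-methylated under neutral conditions (MeI, Ag2O, MeCN, rt, dark) to racemic 2-(1-ethoxyvinyl)-3,4-dimethoxy-4-vinylcyclobut-2-en-1-one F1. The same thermal ring expansion, with the methoxy group turning outward, would then give 2-(1-ethoxyvinyl)-3,4-dimethoxyphenol F2, a monophenol that cannot be oxidised to a quinone. Dilute HCl in THF would hydrolyse its enol ether and rejoin the route at 13. The methyl group at C6–O is thus placed before ring A is made, and the selective methylation is no longer needed.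

2. Step 1. The enol ether may be lost by protonation, or by C-trifluoroacetylation at its CH2 terminus, during the anhydride-induced carbonyl transposition.
Fallback: this sets out from 2. Monohydrolysis (NaOH, 1.0 equiv, MeOH–H2O, 0 °C, then HCl) would give 3-hydroxy-4-methoxycyclobut-3-ene-1,2-dione F3. Treatment with (COCl)2 and cat. DMF in CH2Cl2 would convert it into 3-chloro-4-methoxycyclobut-3-ene-1,2-dione F4. A Stille coupling of this vinylogous acid chloride with tributyl(1-ethoxyvinyl)stannane (PdCl2(PPh3)2, CuI, THF, rt → 50 °C) would install the masked acetyl group under neutral conditions and rejoin the route at 6.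

3. Step 2. The vinyl nucleophile may attack the cross-conjugated dienedione in a conjugate sense, either at the methoxy-bearing ring carbon with loss of methoxide or at the diene terminus. A second addition is also possible.
Fallback: this sets out from 6. Ethynylmagnesium bromide (THF, −78 °C), a nucleophile that strongly prefers direct carbonyl addition, would give racemic 2-(1-ethoxyvinyl)-4-ethynyl-4-hydroxy-3-methoxycyclobut-2-en-1-one F5, which is thermally stable at room temperature. Semihydrogenation (H2, 1 atm, Pd/CaCO3 poisoned with Pb(OAc)2, quinoline, EtOAc, rt) would turn the terminal alkyne into the vinyl group and rejoin the route at 8.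

**Further compounds**
F1 | step 3 | 2-(1-ethoxyvinyl)-3,4-dimethoxy-4-vinylcyclobut-2-en-1-one (racemic) | C=CC1(OC)C(OC)=C(C(=C)OCC)C1=O
F2 | step 3 | 2-(1-ethoxyvinyl)-3,4-dimethoxyphenol | C=C(OCC)c1c(O)ccc(OC)c1OC
F3 | step 1 | 3-hydroxy-4-methoxycyclobut-3-ene-1,2-dione | COC1=C(O)C(=O)C1=O
F4 | step 1 | 3-chloro-4-methoxycyclobut-3-ene-1,2-dione | COC1=C(Cl)C(=O)C1=O
F5 | step 2 | 2-(1-ethoxyvinyl)-4-ethynyl-4-hydroxy-3-methoxycyclobut-2-en-1-one (racemic) | C#CC1(O)C(OC)=C(C(=C)OCC)C1=O
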